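**Plan**

- Retrosynthesis: the formyl C–C bond on ring B (the chlorinated acid ring) and the protecting groups come off first. Ring A (the methyl ester ring) is then de-aromatised to a cyclohexane-1,3-dione and cut at two ring bonds, giving dimethyl malonate and a 4-aryloxyhex-4-en-3-one. The two bonds are ester-bearing carbon to its methyl-bearing neighbour, and the methyl-bearing carbon between the two hydroxyl carbons to the hydroxyl carbon beside the ester carbon.
- Enabling feature: ring A is a resorcinol whose two hydroxyl carbons flank a C-methyl, with one of them next to the ester carbon. This is the oxygen pattern of a 2,4-dioxocyclohexane-1-carboxylate, one dehydrogenation below the arene.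
- The enone is cut at its C=C (olefination with acetaldehyde) and at the alkyl C–O bond (carbenoid O–H insertion into the ring B phenol), so the crowded ether oxygen is never made by coupling two arenes.
- Forward: ring B is bought as orsellinic acid and dressed (tert-butyl ester, 4-O-benzyl, 5-chloro). The ether oxygen is attached, the enone is made, and ring A is built by Michael–Claisen annulation and aromatised. Debenzylation, ortho-formylation and ester acidolysis finish the route.
- Stereochemistry: the target has no stereocentre. The sp3 centres of 7, 11 and 12 and the alkene geometry of 9 are uncontrolled and disappear on aromatisation.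

Key step: step 7

Remark: enone 9 is drawn as the Z isomer expected from the olefination, and either geometry serves equally in step 7. Compounds 7, 11 and 12 are handled as stereoisomer mixtures (12 also as keto–enol tautomers).

**Route**

Step 1
Reactants: 1 orsellinic acid (2,4-dihydroxy-6-methylbenzoic acid)
Product: 2 tert-butyl 2,4-dihydroxy-6-methylbenzoate
Conditions: tert-butyl 2,2,2-trichloroacetimidate (2.5 equiv), THF/cyclohexane, 23 °C
Reagents that add atoms: tert-butyl 2,2,2-trichloroacetimidate, CC(C)(C)OC(=N)C(Cl)(Cl)Cl
Why: Uncatalysed imidate esterification, in which the carboxylic acid protonates the imidate and the ion pair collapses at the carboxylate oxygen, so the hindered carbonyl carbon is never attacked, the less acidic phenols stay free, and room temperature avoids decarboxylation of the β-resorcylic acid.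

Step 2
Reactants: 2 tert-butyl 2,4-dihydroxy-6-methylbenzoate
Product: 3 tert-butyl 4-(benzyloxy)-2-hydroxy-6-methylbenzoate
Conditions: BnBr (1.05 equiv), K2CO3 (1.1 equiv), acetone, reflux
Reagents that add atoms: benzyl bromide, BrCc1ccccc1
Why: Williamson etherification selective for the 4-OH, because the 2-OH is hydrogen-bonded to the ester carbonyl and is both less acidic and less nucleophilic.

Step 3
Reactants: 3 tert-butyl 4-(benzyloxy)-2-hydroxy-6-methylbenzoate
Product: 4 tert-butyl 4-(benzyloxy)-3-chloro-6-hydroxy-2-methylbenzoate
Conditions: NCS (1.05 equiv), MeCN, 23 °C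
Reagents that add atoms: N-chlorosuccinimide, O=C1CCC(=O)N1Cl
Why: Electrophilic aromatic chlorination goes para to the free phenol and ortho to the benzyloxy group (the resorcinol 4-type position) rather than to the crowded carbon between the two oxygens, and NCS avoids the HCl load of SO2Cl2 that would endanger the tert-butyl ester.

Step 4
Reactants: 5 diethyl (2-oxobutyl)phosphonate
Product: 6 diethyl (1-diazo-2-oxobutyl)phosphonate
Conditions: 4-acetamidobenzenesulfonyl azide (1.1 equiv), K2CO3, MeCN, 0 to 23 °C
Reagents that add atoms: 4-acetamidobenzenesulfonyl azide, CC(=O)Nc1ccc(cc1)S(=O)(=O)N=[N+]=[N-]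
Why: Regitz diazo transfer to the doubly activated methylene of a β-ketophosphonate, the same transformation that turns the lower homologue into the Ohira–Bestmann reagent.

Step 5
Reactants: 4 tert-butyl 4-(benzyloxy)-3-chloro-6-hydroxy-2-methylbenzoate; 6 diethyl (1-diazo-2-oxobutyl)phosphonate
Product: 7 tert-butyl 4-(benzyloxy)-3-chloro-6-{[1-(diethoxyphosphoryl)-2-oxobutyl]oxy}-2-methylbenzoate
Conditions: Rh2(OAc)4 (2 mol%), toluene, 80 °C, slow addition of 6 (1.3 equiv)
Reagents that add atoms: none
Why: Rhodium-carbenoid O–H insertion, in which the electrophilic acceptor/acceptor carbenoid is captured by the phenol oxygen (oxonium ylide, then proton shift), forming the hindered alkyl aryl ether and placing the phosphonate on the carbon that must become the enone α-carbon.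

Step 6
Reactants: 7 tert-butyl 4-(benzyloxy)-3-chloro-6-{[1-(diethoxyphosphoryl)-2-oxobutyl]oxy}-2-methylbenzoate; 8 acetaldehyde
Product: 9 tert-butyl 4-(benzyloxy)-3-chloro-2-methyl-6-{[(2Z)-4-oxohex-2-en-3-yl]oxy}benzoate
Conditions: NaH (1.1 equiv), THF, 0 °C; then CH3CHO (3 equiv), −78 to 23 °C
Reagents that add atoms: none
Why: Horner–Wadsworth–Emmons olefination of the ketone- and phosphonate-stabilised carbanion fixes the C=C position without any question of which ketone α-carbon enolises, and the weakly basic anion neither enolises acetaldehyde nor attacks the hindered aryl ester.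

Step 7
Reactants: 9 tert-butyl 4-(benzyloxy)-3-chloro-2-methyl-6-{[(2Z)-4-oxohex-2-en-3-yl]oxy}benzoate; 10 dimethyl malonate
Product: 12 methyl 5-[5-(benzyloxy)-2-(tert-butoxycarbonyl)-4-chloro-3-methylphenoxy]-3,6-dimethyl-2,4-dioxocyclohexane-1-carboxylate, via Michael adduct 11 (not isolated)
Conditions: dimethyl malonate (1.2 equiv), NaOMe (1.3 equiv), MeOH, reflux; then 1 M HCl to pH 3, 0 °C
Reagents that add atoms: none
Why: Methoxide forms the malonate anion, which adds to the methyl-bearing β-carbon of the enone; proton exchange then gives the enolate at the ethyl α-carbon, which acylates one malonate ester with loss of methoxide, and the dione is drained from all equilibria as its doubly stabilised enolate. The closest known reaction type is the Michael–Claisen (Michael–Dieckmann) condensation of malonates with alkyl propenyl ketones to 2,4-dioxocyclohexane-1-carboxylates, the only new element being the aryloxy group on the enone α-carbon. The ring closes in a 6-(enolendo)-exo-trig mode, while every alternative closure onto a malonate ester or the ketone would be four-membered. Four sp3 centres (C-1, C-3, C-5, C-6) form without control and are all erased at aromatisation, so none needs to be set. Regioselectivity is secured because the enone has a single β-carbon and only the ethyl α-carbon can reach an ester through a six-membered transition state. Chemoselectivity against closure of the transient α-aryloxy enolate onto the ring B ester is secured because that ester is tert-butyl with two ortho substituents and such a closure would have to create a quaternary carbon.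

Step 8
Reactants: 12 methyl 5-[5-(benzyloxy)-2-(tert-butoxycarbonyl)-4-chloro-3-methylphenoxy]-3,6-dimethyl-2,4-dioxocyclohexane-1-carboxylate
Product: 13 methyl 3-[5-(benzyloxy)-2-(tert-butoxycarbonyl)-4-chloro-3-methylphenoxy]-4,6-dihydroxy-2,5-dimethylbenzoate
Conditions: DDQ (1.1 equiv), 1,4-dioxane, 23 to 60 °C
Reagents that add atoms: none
Why: DDQ dehydrogenation of a cyclohexane-1,3-dione to a resorcinol, by hydride abstraction from C-6 of the enolised β-keto ester, loss of the C-5 proton and tautomerisation, with the simple benzyl ether and the tert-butyl ester inert to the quinone.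

Step 9
Reactants: 13 methyl 3-[5-(benzyloxy)-2-(tert-butoxycarbonyl)-4-chloro-3-methylphenoxy]-4,6-dihydroxy-2,5-dimethylbenzoate
Product: 14 methyl 3-[2-(tert-butoxycarbonyl)-4-chloro-5-hydroxy-3-methylphenoxy]-4,6-dihydroxy-2,5-dimethylbenzoate
Conditions: H2 (1 atm), 5% Pd/C, EtOAc, 23 °C, stopped at full conversion
Reagents that add atoms: none
Why: Catalytic hydrogenolysis of the aryl benzyl ether, which in neutral ethyl acetate without added base is much faster than hydrodechlorination of the aryl chloride and leaves both esters untouched.

Step 10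
Reactants: 14 methyl 3-[2-(tert-butoxycarbonyl)-4-chloro-5-hydroxy-3-methylphenoxy]-4,6-dihydroxy-2,5-dimethylbenzoate
Product: 16 methyl 3-[2-(tert-butoxycarbonyl)-4-chloro-6-formyl-5-hydroxy-3-methylphenoxy]-4,6-dihydroxy-2,5-dimethylbenzoate, via hydroxymethyl phenol 15 (not isolated)
Conditions: MgCl2 (4 equiv), Et3N (8 equiv), paraformaldehyde (10 equiv), MeCN, 80 °C; then cold 1 M HCl
Reagents that add atoms: paraformaldehyde (as formaldehyde), C=O
Why: Magnesium-mediated ortho-formylation of a phenol (Casnati–Skattebøl), in which the magnesium phenoxide is hydroxymethylated at its one free ortho carbon, the only aromatic C–H in the molecule, and the benzylic alkoxide is oxidised by hydride transfer to a second formaldehyde, under basic conditions that keep the tert-butyl ester.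

Step 11
Reactants: 16 methyl 3-[2-(tert-butoxycarbonyl)-4-chloro-6-formyl-5-hydroxy-3-methylphenoxy]-4,6-dihydroxy-2,5-dimethylbenzoate
Product: 17 3-chloro-6-[2,4-dihydroxy-5-(methoxycarbonyl)-3,6-dimethylphenoxy]-5-formyl-4-hydroxy-2-methylbenzoic acid (CNP0210944.0)
Conditions: TFA/CH2Cl2 (1:3), 0 to 23 °C
Reagents that add atoms: none
Why: Acidolysis of the tert-butyl ester by alkyl–oxygen cleavage (loss of isobutene) does not depend on access to the hindered carbonyl and leaves the methyl ester, aldehyde, phenols and aryl chloride unchanged.

**Compound list**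

1 | orsellinic acid (2,4-dihydroxy-6-methylbenzoic acid) | Cc1cc(O)cc(O)c1C(=O)O | starting material
2 | tert-butyl 2,4-dihydroxy-6-methylbenzoate | Cc1cc(O)cc(O)c1C(=O)OC(C)(C)C | intermediate
3 | tert-butyl 4-(benzyloxy)-2-hydroxy-6-methylbenzoate | Cc1cc(OCc2ccccc2)cc(O)c1C(=O)OC(C)(C)C | intermediate
4 | tert-butyl 4-(benzyloxy)-3-chloro-6-hydroxy-2-methylbenzoate | Cc1c(Cl)c(OCc2ccccc2)cc(O)c1C(=O)OC(C)(C)C | intermediate
5 | diethyl (2-oxobutyl)phosphonate | CCC(=O)CP(=O)(OCC)OCC | starting material
6 | diethyl (1-diazo-2-oxobutyl)phosphonate | CCC(=O)C(=[N+]=[N-])P(=O)(OCC)OCC | intermediate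
7 | tert-butyl 4-(benzyloxy)-3-chloro-6-{[1-(diethoxyphosphoryl)-2-oxobutyl]oxy}-2-methylbenzoate (racemic) | CCC(=O)C(Oc1cc(OCc2ccccc2)c(Cl)c(C)c1C(=O)OC(C)(C)C)P(=O)(OCC)OCC | intermediate
8 | acetaldehyde | CC=O | starting material
9 | tert-butyl 4-(benzyloxy)-3-chloro-2-methyl-6-{[(2Z)-4-oxohex-2-en-3-yl]oxy}benzoate | CCC(=O)/C(Oc1cc(OCc2ccccc2)c(Cl)c(C)c1C(=O)OC(C)(C)C)=C/C | intermediate
10 | dimethyl malonate | COC(=O)CC(=O)OC | starting material
11 | dimethyl 2-{3-[5-(benzyloxy)-2-(tert-butoxycarbonyl)-4-chloro-3-methylphenoxy]-4-oxohexan-2-yl}propanedioate (Michael adduct, diastereomer mixture, not isolated) | CCC(=O)C(Oc1cc(OCc2ccccc2)c(Cl)c(C)c1C(=O)OC(C)(C)C)C(C)C(C(=O)OC)C(=O)OC | intermediate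
12 | methyl 5-[5-(benzyloxy)-2-(tert-butoxycarbonyl)-4-chloro-3-methylphenoxy]-3,6-dimethyl-2,4-dioxocyclohexane-1-carboxylate (mixture of epimers and enol tautomers) | COC(=O)C1C(C)C(Oc2cc(OCc3ccccc3)c(Cl)c(C)c2C(=O)OC(C)(C)C)C(=O)C(C)C1=O | intermediate
13 | methyl 3-[5-(benzyloxy)-2-(tert-butoxycarbonyl)-4-chloro-3-methylphenoxy]-4,6-dihydroxy-2,5-dimethylbenzoate | COC(=O)c1c(C)c(Oc2cc(OCc3ccccc3)c(Cl)c(C)c2C(=O)OC(C)(C)C)c(O)c(C)c1O | intermediate
14 | methyl 3-[2-(tert-butoxycarbonyl)-4-chloro-5-hydroxy-3-methylphenoxy]-4,6-dihydroxy-2,5-dimethylbenzoate | COC(=O)c1c(C)c(Oc2cc(O)c(Cl)c(C)c2C(=O)OC(C)(C)C)c(O)c(C)c1O | intermediate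
15 | methyl 3-[2-(tert-butoxycarbonyl)-4-chloro-5-hydroxy-6-(hydroxymethyl)-3-methylphenoxy]-4,6-dihydroxy-2,5-dimethylbenzoate (not isolated) | COC(=O)c1c(C)c(Oc2c(CO)c(O)c(Cl)c(C)c2C(=O)OC(C)(C)C)c(O)c(C)c1O | intermediate
16 | methyl 3-[2-(tert-butoxycarbonyl)-4-chloro-6-formyl-5-hydroxy-3-methylphenoxy]-4,6-dihydroxy-2,5-dimethylbenzoate | COC(=O)c1c(C)c(Oc2c(C=O)c(O)c(Cl)c(C)c2C(=O)OC(C)(C)C)c(O)c(C)c1O | intermediate
17 | 3-chloro-6-[2,4-dihydroxy-5-(methoxycarbonyl)-3,6-dimethylphenoxy]-5-formyl-4-hydroxy-2-methylbenzoic acid (CNP0210944.0) | COC(=O)c1c(C)c(Oc2c(C=O)c(O)c(Cl)c(C)c2C(=O)O)c(O)c(C)c1O | target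

**Step count**

Total: 11 steps. Longest linear sequence: 10 steps (1, 2, 3, 5, 6, 7, 8, 9, 10, 11); step 4 is a one-step side branch.

**Steps most likely to fail**

Step 7. The α-oxygen makes the enone a push–pull alkene, so the conjugate addition may stall or reverse at the temperature needed. Enolate side reactions would then take over: closure of the α-aryloxy enolate onto the ring B ester, or expulsion of aryloxide. The fallback separates the two bond formations and activates the electrophile instead of the nucleophile. Setting out from 10, silylation (TMSOTf, Et3N, Et2O, 0 °C) gives the ketene silyl acetal methyl 3-methoxy-3-[(trimethylsilyl)oxy]prop-2-enoate F1. Mukaiyama–Michael addition of F1 to 9 with catalytic Sc(OTf)3 in CH2Cl2 at −78 °C traps the adduct irreversibly as the silyl enol ether dimethyl 2-{3-[5-(benzyloxy)-2-(tert-butoxycarbonyl)-4-chloro-3-methylphenoxy]-4-[(trimethylsilyl)oxy]hex-3-en-2-yl}propanedioate F2, so no free α-aryloxy enolate is present during the C–C bond formation. Mild aqueous acid releases the Michael adduct 11, which is isolated and closed separately with NaOMe in MeOH at 23 °C. The route is rejoined at 12.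

Step 8. The product is a hydroquinone mono-aryl ether (the 6-OH is para to the aryloxy group), so over-oxidation to a quinone with loss of the aryloxy group is possible, as is oxidative attack at the benzyl ether. The fallback replaces hydride abstraction by halogenation–dehydrohalogenation, the classical way of aromatising 3-methyl dihydroresorcylates. Setting out from 12, NCS (1.0 equiv, CH2Cl2, 0 °C) chlorinates the doubly activated C-3 to give methyl 5-[5-(benzyloxy)-2-(tert-butoxycarbonyl)-4-chloro-3-methylphenoxy]-3-chloro-3,6-dimethyl-2,4-dioxocyclohexane-1-carboxylate F3. Heating F3 with LiCl and Li2CO3 in DMF at 100 °C eliminates HCl (allylic shift of chloride through the enol, then elimination), with the carbonate protecting the tert-butyl ester. The route is rejoined at 13.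

Step 10. The phenol is deactivated (ortho chlorine, para ester) and the reacting carbon lies between the hydroxyl and the bulky aryloxy group. The magnesium phenoxide may therefore fail to hydroxymethylate, or the sequence may stop at the benzylic alcohol stage for lack of hydride transfer. The fallback is a Rieche formylation. Setting out from 14, TiCl4 (5 equiv) and dichloromethyl methyl ether in CH2Cl2 at 0 to 23 °C deliver the electrophile through the titanium phenoxide to the same ortho carbon. The Lewis acid cleaves the tert-butyl ester in the same operation, and hydrolytic work-up gives the aldehyde acid. The route is rejoined directly at 17 and step 11 falls away; this fallback makes no compound outside the list (F0).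

**Further compounds**

F1 | step 7 | methyl 3-methoxy-3-[(trimethylsilyl)oxy]prop-2-enoate | COC(=O)C=C(OC)O[Si](C)(C)C
F2 | step 7 | dimethyl 2-{3-[5-(benzyloxy)-2-(tert-butoxycarbonyl)-4-chloro-3-methylphenoxy]-4-[(trimethylsilyl)oxy]hex-3-en-2-yl}propanedioate (alkene isomer and diastereomer mixture) | CCC(O[Si](C)(C)C)=C(Oc1cc(OCc2ccccc2)c(Cl)c(C)c1C(=O)OC(C)(C)C)C(C)C(C(=O)OC)C(=O)OC
F3 | step 8 | methyl 5-[5-(benzyloxy)-2-(tert-butoxycarbonyl)-4-chloro-3-methylphenoxy]-3-chloro-3,6-dimethyl-2,4-dioxocyclohexane-1-carboxylate (diastereomer mixture) | COC(=O)C1C(C)C(Oc2cc(OCc3ccccc3)c(Cl)c(C)c2C(=O)OC(C)(C)C)C(=O)C(C)(Cl)C1=O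
F0 | step 10 | none | none
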